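A direct plan would make ring A by hand: dimethyl 3-oxopentanedioate A1 would be prenylated twice and capped as the methoxymethyl enol ether A2, while 2-chloro-3',4'-dihydroxyacetophenone A3 would be taken in three steps to the 2-alkoxy-1,3-diketone A4.
The dianion of A4 would acylate one ester of A2 and, after a switch to Mg(OMe)2 in MeOH, a Claisen closure would aromatise ring A to the o-hydroxyaryl diketone A5; warm methanolic HCl would then close ring C at O1–C2 and strip four MOM groups.
Weakest, the one-flask dianion acylation and Claisen aromatisation that gives A5: it would have no precedent, a strongly basic dianion would have to add to a hindered α-branched ester with an acidic C–H beside it, the closure would have to beat pyranone and aldol folding, and it would consume two equivalents of the four-step diketone A4 at the point where the branches meet.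
Weak, the run-up to A2: a statistical double alkylation (2,4- against 2,2- and O-alkylation) and an enol ether formed as an E/Z mixture of which one isomer can fold, all to build a ring that is sold as phloroglucinol.
Weak, the closing acid step: 1 M HCl at 45 °C would have to cleave four acetals, one wedged between both prenyl groups, on the finished polyphenol, under conditions that close o-prenylphenols to dimethylchromans, and this at the last step.

**Retrosynthetic overview**
The new route cuts ring C at C4–C4a and O1–C2 in one thermal step: 2,4-diprenylphloroglucinol and an α-pivaloyloxy aroylacetate (as its acylketene) should give the fully substituted flavonol tripivalate, and methoxide then frees the target.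
The feature used is the hexasubstituted ring A, in which C4a is the only carbon that bears neither oxygen nor prenyl: the phloroglucinol partner has one free ring carbon, flanked by two equivalent hydroxyls, so the union can give only the 5,7-dihydroxy-6,8-diprenyl pattern.
Ring order: rings A and B are bought as arenes (phloroglucinol, protocatechuic acid) and never closed; ring C is the only ring made, it is made last, and it closes at carbon (C4–C4a) before oxygen (O1–C2).
The prenyl groups come from two directed ortho-lithiations and the C3 oxygen from an α-acyloxylation; the plan has no ring A cyclisation, no enol ether geometry, no sacrificial equivalent of an advanced fragment and no mineral acid after the prenyl groups are in place.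

Key step: step 7

Remark on the chemistry: the target has no stereocentre; the one stereocentre the route passes through (the α-carbon of the keto ester) is racemic and becomes the sp2 carbon C3 in the key step. Phloroglucinol, chloromethyl methyl ether, prenyl bromide, protocatechuic acid, pivaloyl chloride, potassium ethyl malonate and PhI(OCOt-Bu)2 are taken as commercial.

**Route**

Step 1
Reactants: 1 phloroglucinol (benzene-1,3,5-triol); 2 chloromethyl methyl ether
Product: 3 1,3,5-tris(methoxymethoxy)benzene
Conditions: NaH (3.6 equiv), DMF, 0 °C; 2 (3.6 equiv), 0 °C → rt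
Reagents that add atoms: chloromethyl methyl ether 2, COCCl
Why: Williamson-type O-alkylation of the three phenoxides by the hard, oxocarbenium-like chloride should give the triacetal, which turns every ring oxygen into a director for ortho-lithiation.

Step 2
Reactants: 3 1,3,5-tris(methoxymethoxy)benzene; 4 prenyl bromide (1-bromo-3-methylbut-2-ene)
Product: 6 1,3,5-tris(methoxymethoxy)-2,4-bis(3-methylbut-2-enyl)benzene, via monoprenyl arene 5 (not isolated)
Conditions: n-BuLi (1.05 equiv), TMEDA, THF, 0 °C; 4 (1.0 equiv), −78 °C → rt; same cycle repeated once in the same flask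
Reagents that add atoms: prenyl bromide 4, CC(C)=CCBr
Why: Directed ortho-metalation between two OMOM groups followed by SN2 allylation of the aryllithium at the unhindered CH2 of the bromide should work twice, because after the first cycle the two remaining ring hydrogens are equivalent and each still lies between two OMOM groups, so only the 2,4-pattern can form.

Step 3
Reactants: 6 1,3,5-tris(methoxymethoxy)-2,4-bis(3-methylbut-2-enyl)benzene
Product: 8 2,4-bis(3-methylbut-2-enyl)benzene-1,3,5-triol, via tris(trimethylsilyl) ether 7 (not isolated)
Conditions: Me3SiOTf (6.6 equiv), 2,2'-bipyridyl (9.9 equiv), MeCN, 0 °C → rt, Ar; then H2O, rt; aq NaHCO3 work-up, degassed solvents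
Reagents that add atoms: none
Why: Silyl triflate/bipyridyl cleavage of aromatic MOM ethers should turn each ArO–CH2OMe into ArO–SiMe3 while the methoxymethyl unit passes to bipyridyl, and water then hydrolyses the three silyl ethers, so that no free Brønsted acid meets the two prenyl groups.

Step 4
Reactants: 9 3,4-dihydroxybenzoic acid (protocatechuic acid); 10 pivaloyl chloride
Product: 12 3,4-bis(pivaloyloxy)benzoic acid, via mixed pivalic anhydride 11 (not isolated)
Conditions: 10 (3.3 equiv), pyridine, DMAP (cat.), CH2Cl2, 0 °C → rt; then H2O–THF, rt; 1 M HCl wash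
Reagents that add atoms: pivaloyl chloride 10, CC(C)(C)C(=O)Cl; water, O
Why: Nucleophile-catalysed acylation should cap both phenols, and the mixed anhydride formed at the carboxyl group is returned to the acid by water, which attacks the aroyl and not the hindered pivaloyl carbonyl and leaves the aryl pivalates alone.

Step 5
Reactants: 12 3,4-bis(pivaloyloxy)benzoic acid; 13 potassium ethyl malonate (KO2CCH2CO2Et)
Product: 16 ethyl 3-[3,4-bis(pivaloyloxy)phenyl]-3-oxopropanoate, via acid chloride 14 (not isolated), via aroylmalonic half ester 15 (not isolated)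
Conditions: (COCl)2 (1.3 equiv), DMF (cat.), CH2Cl2, 0 °C → rt, evaporate; 13 (2.1 equiv), MgCl2 (2.5 equiv), Et3N (3.2 equiv), MeCN, 0 °C → rt; 1 M HCl, rt
Reagents that add atoms: potassium ethyl malonate 13, CCOC(=O)CC(=O)[O-].[K+]
Why: Acid chloride formation followed by C-acylation of the magnesium enolate of the malonate half ester (Masamune/Rathke-type acylation) and decarboxylation on acidification should give the β-keto ester, the aryl pivalates being inert to the soft magnesium enolate and to brief dilute acid.

Step 6
Reactants: 16 ethyl 3-[3,4-bis(pivaloyloxy)phenyl]-3-oxopropanoate; 17 bis(pivaloyloxy)iodobenzene, PhI(OCOt-Bu)2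
Product: 18 ethyl 3-[3,4-bis(pivaloyloxy)phenyl]-3-oxo-2-(pivaloyloxy)propanoate (racemic)
Conditions: 17 (1.1 equiv), t-BuCO2H (3 equiv), MeCN, 40 °C
Reagents that add atoms: bis(pivaloyloxy)iodobenzene 17, CC(C)(C)C(=O)OI(OC(=O)C(C)(C)C)c1ccccc1
Why: α-Acyloxylation of a β-keto ester by a trivalent iodine dicarboxylate (the pivalate counterpart of the PhI(OAc)2 α-acetoxylation) should proceed by ligand exchange of the enol at iodine and displacement of iodobenzene by pivalate at carbon, the more hindered product enolising too slowly for a second oxidation; the new stereocentre is racemic and is erased in step 7.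

Step 7
Reactants: 8 2,4-bis(3-methylbut-2-enyl)benzene-1,3,5-triol; 18 ethyl 3-[3,4-bis(pivaloyloxy)phenyl]-3-oxo-2-(pivaloyloxy)propanoate
Product: 21 2-[3,4-bis(pivaloyloxy)phenyl]-5,7-dihydroxy-6,8-bis(3-methylbut-2-enyl)-4-oxo-4H-chromen-3-yl pivalate, via aroylketene 19 (not isolated), via aryl triketone 20 (not isolated)
Conditions: 18 (1.5 equiv), Ph2O (ca. 2 M), 210 °C (microwave), 15 min, Ar stream (EtOH and H2O swept out)
Reagents that add atoms: none
Why: Proposed new method: at about 200 °C the enol of 18 should lose ethanol through a six-membered transition state to give the α-oxoketene 19, which acylates the only unsubstituted ring carbon of 8 (the future C4a), either by direct Friedel–Crafts-type attack of the phloroglucinol or by reversible O-acylation and thermal 1,3-acyl shift, to give triketone 20; one of its two equivalent ortho hydroxyls then adds to the aryl ketone (6-exo-trig) and water is lost, so ring C closes first at the C4–C4a carbon–carbon bond and then at O1–C2. The closest known reaction is the Mentzer pyrone synthesis, in which phloroglucinol and ethyl aroylacetates give 5,7-dihydroxyflavones when heated without catalyst at about 240 °C; new are the α-pivaloyloxy group on the ketene, which brings in the C3 oxygen at the right oxidation level, and a phloroglucinol that carries two prenyl groups. No stereocentre is formed, since the racemic α-carbon of 18 becomes the sp2 carbon C3. Regiochemistry needs no control because 8 has exactly one free ring carbon and a mirror plane through it; carbon over oxygen acylation should be secured by reversibility, since aryl β-keto esters return the ketene on heating while C-acylation followed by dehydration to the aromatic pyranone is a sink; the chromone is expected over the 4-arylcoumarin because no acid is present to activate the hindered, acyloxy-substituted aryl ketone for a Pechmann-type attack. The prenyl groups should survive because the medium holds no acid stronger than a phenol and the exposure is short, o-prenylphenols being formed and kept at similar temperatures in aromatic Claisen rearrangements, and the bulky pivaloyl group should migrate too slowly to scramble the enediol pattern of 18.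

Step 8
Reactants: 21 2-[3,4-bis(pivaloyloxy)phenyl]-5,7-dihydroxy-6,8-bis(3-methylbut-2-enyl)-4-oxo-4H-chromen-3-yl pivalate
Product: 22 2-(3,4-dihydroxyphenyl)-3,5,7-trihydroxy-6,8-bis(3-methylbut-2-enyl)-4H-chromen-4-one (6,8-diprenylquercetin)
Conditions: NaOMe (6 equiv), MeOH–THF 3:1 (degassed), 0 °C → rt, Ar; AcOH to pH 6 at 0 °C
Reagents that add atoms: none
Why: Methoxide transesterification should remove the enol pivalate and both aryl pivalates (and any stray O-acyl group from step 7) as methyl pivalate, the prenyl groups being inert to base and the exclusion of oxygen protecting the polyphenolate from autoxidation.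

**Compound list**
1 | phloroglucinol (benzene-1,3,5-triol) | Oc1cc(O)cc(O)c1 | starting material
2 | chloromethyl methyl ether | COCCl | starting material
3 | 1,3,5-tris(methoxymethoxy)benzene | COCOc1cc(OCOC)cc(OCOC)c1 | intermediate
4 | prenyl bromide (1-bromo-3-methylbut-2-ene) | CC(C)=CCBr | starting material
5 | 1,3,5-tris(methoxymethoxy)-2-(3-methylbut-2-enyl)benzene (not isolated) | COCOc1cc(OCOC)c(CC=C(C)C)c(OCOC)c1 | intermediate
6 | 1,3,5-tris(methoxymethoxy)-2,4-bis(3-methylbut-2-enyl)benzene | COCOc1cc(OCOC)c(CC=C(C)C)c(OCOC)c1CC=C(C)C | intermediate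
7 | 2,4-bis(3-methylbut-2-enyl)-1,3,5-tris(trimethylsilyloxy)benzene (not isolated) | C[Si](C)(C)Oc1cc(O[Si](C)(C)C)c(CC=C(C)C)c(O[Si](C)(C)C)c1CC=C(C)C | intermediate
8 | 2,4-bis(3-methylbut-2-enyl)benzene-1,3,5-triol (2,4-diprenylphloroglucinol) | CC(C)=CCc1c(O)cc(O)c(CC=C(C)C)c1O | intermediate
9 | 3,4-dihydroxybenzoic acid (protocatechuic acid) | O=C(O)c1ccc(O)c(O)c1 | starting material
10 | pivaloyl chloride | CC(C)(C)C(=O)Cl | starting material
11 | 3,4-bis(pivaloyloxy)benzoic pivalic anhydride (not isolated) | CC(C)(C)C(=O)OC(=O)c1ccc(OC(=O)C(C)(C)C)c(OC(=O)C(C)(C)C)c1 | intermediate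
12 | 3,4-bis(pivaloyloxy)benzoic acid | O=C(O)c1ccc(OC(=O)C(C)(C)C)c(OC(=O)C(C)(C)C)c1 | intermediate
13 | potassium ethyl malonate (KO2CCH2CO2Et) | CCOC(=O)CC(=O)[O-].[K+] | starting material
14 | 3,4-bis(pivaloyloxy)benzoyl chloride (not isolated) | O=C(Cl)c1ccc(OC(=O)C(C)(C)C)c(OC(=O)C(C)(C)C)c1 | intermediate
15 | 2-[3,4-bis(pivaloyloxy)benzoyl]-3-ethoxy-3-oxopropanoic acid (racemic, drawn neutral, not isolated) | CCOC(=O)C(C(=O)O)C(=O)c1ccc(OC(=O)C(C)(C)C)c(OC(=O)C(C)(C)C)c1 | intermediate
16 | ethyl 3-[3,4-bis(pivaloyloxy)phenyl]-3-oxopropanoate | CCOC(=O)CC(=O)c1ccc(OC(=O)C(C)(C)C)c(OC(=O)C(C)(C)C)c1 | intermediate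
17 | bis(pivaloyloxy)iodobenzene, PhI(OCOt-Bu)2 | CC(C)(C)C(=O)OI(OC(=O)C(C)(C)C)c1ccccc1 | starting material
18 | ethyl 3-[3,4-bis(pivaloyloxy)phenyl]-3-oxo-2-(pivaloyloxy)propanoate (racemic) | CCOC(=O)C(OC(=O)C(C)(C)C)C(=O)c1ccc(OC(=O)C(C)(C)C)c(OC(=O)C(C)(C)C)c1 | intermediate
19 | [3,4-bis(pivaloyloxy)benzoyl](pivaloyloxy)ketene (not isolated) | O=C=C(OC(=O)C(C)(C)C)C(=O)c1ccc(OC(=O)C(C)(C)C)c(OC(=O)C(C)(C)C)c1 | intermediate
20 | 1-[3,4-bis(pivaloyloxy)phenyl]-1,3-dioxo-3-[2,4,6-trihydroxy-3,5-bis(3-methylbut-2-enyl)phenyl]propan-2-yl pivalate (racemic, not isolated) | CC(C)=CCc1c(O)c(CC=C(C)C)c(O)c(C(=O)C(OC(=O)C(C)(C)C)C(=O)c2ccc(OC(=O)C(C)(C)C)c(OC(=O)C(C)(C)C)c2)c1O | intermediate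
21 | 2-[3,4-bis(pivaloyloxy)phenyl]-5,7-dihydroxy-6,8-bis(3-methylbut-2-enyl)-4-oxo-4H-chromen-3-yl pivalate | CC(C)=CCc1c(O)c(CC=C(C)C)c2oc(-c3ccc(OC(=O)C(C)(C)C)c(OC(=O)C(C)(C)C)c3)c(OC(=O)C(C)(C)C)c(=O)c2c1O | intermediate
22 | 2-(3,4-dihydroxyphenyl)-3,5,7-trihydroxy-6,8-bis(3-methylbut-2-enyl)-4H-chromen-4-one (achiral) | CC(C)=CCc1c(O)c(CC=C(C)C)c2oc(-c3ccc(O)c(O)c3)c(O)c(=O)c2c1O | target

Total step count: 8. Longest linear sequence: 5 (steps 1, 2, 3, 7, 8; the branch through steps 4, 5, 6, 7, 8 is equally long).

**Steps most likely to fail**

Step 7 (the step that carries the label).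
- What may go wrong: a prenyl group could close onto a neighbouring phenol oxygen before the ring carbon is acylated; the pivaloyl group could shift within the enediol of 18 before the ketene forms; O-acylation might not funnel to carbon at a temperature the prenyl groups tolerate.
- The fallback uses known reactions, forms the same bonds stepwise and cold, and sets out from 6. A third directed ortho-lithiation (n-BuLi, TMEDA, THF, 0 °C) at the last ring hydrogen and acylation with N-methoxy-N-methyl-2-(pivaloyloxy)acetamide would give 2-oxo-2-[2,4,6-tris(methoxymethoxy)-3,5-bis(3-methylbut-2-enyl)phenyl]ethyl pivalate F1.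
- Its lithium enolate (LiN(SiMe3)2, 2.1 equiv, THF, −78 °C) would be C-acylated by acid chloride 14 (made from 12 as in step 5) in a Claisen-type condensation. This would give 1-[3,4-bis(pivaloyloxy)phenyl]-1,3-dioxo-3-[2,4,6-tris(methoxymethoxy)-3,5-bis(3-methylbut-2-enyl)phenyl]propan-2-yl pivalate F2.
- The silyl triflate/bipyridyl conditions of step 3 would free the three phenols and bring the fallback back to the route at 20. Compound 20 would close to 21 on warming in toluene with a trace of AcOH, the known cyclodehydration of o-hydroxyaryl 1,3-diketones.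

Step 2.
- What may go wrong: allylic transposition during the alkylation would give 1,1-dimethylallyl groups; lithiation at the benzylic, allylic CH2 of the first prenyl group could compete in the second cycle; the second cycle could stay incomplete.
- The fallback sets out from 3 and replaces organolithium alkylation by cross-coupling. Two-fold bromination (NBS, 2.0 equiv, MeCN, 0 °C) would give 2,4-dibromo-1,3,5-tris(methoxymethoxy)benzene F3.
- A double Stille coupling with tributyl(3-methylbut-2-enyl)stannane would then return to the route at 6. Proposed conditions are the zerovalent palladium complex Pd(P(t-Bu)3)2, CsF, dioxane, 90 °C.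

Step 3.
- What may go wrong: the released methoxymethyl unit could be captured by the free, very nucleophilic ring carbon; the acetal between the two prenyl groups could cleave slowly, and longer exposure could close a prenyl group onto oxygen.
- The fallback drops protecting groups altogether and sets out from 1. Direct two-fold C-prenylation of the phloroglucinolate with 4 (2 equiv, aq KOH, 0 °C, Ar) is a known but unselective alkylation. It would give 8 beside mono- and over-alkylated material that chromatography removes, and so comes back to the route at 8, replacing steps 1 to 3.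
- It makes no compound outside the compound list (F0).

Further compounds
F1 | step 7 | 2-oxo-2-[2,4,6-tris(methoxymethoxy)-3,5-bis(3-methylbut-2-enyl)phenyl]ethyl pivalate | CC(C)(C)C(=O)OCC(=O)c1c(OCOC)c(CC=C(C)C)c(OCOC)c(CC=C(C)C)c1OCOC
F2 | step 7 | 1-[3,4-bis(pivaloyloxy)phenyl]-1,3-dioxo-3-[2,4,6-tris(methoxymethoxy)-3,5-bis(3-methylbut-2-enyl)phenyl]propan-2-yl pivalate (racemic) | CC(C)(C)C(=O)OC(C(=O)c1ccc(OC(=O)C(C)(C)C)c(OC(=O)C(C)(C)C)c1)C(=O)c1c(OCOC)c(CC=C(C)C)c(OCOC)c(CC=C(C)C)c1OCOC
F3 | step 2 | 2,4-dibromo-1,3,5-tris(methoxymethoxy)benzene | COCOc1cc(OCOC)c(Br)c(OCOC)c1Br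
F0 | step 3 | none | none
A1 | direct plan | dimethyl 3-oxopentanedioate | COC(=O)CC(=O)CC(=O)OC
A2 | direct plan | dimethyl 3-(methoxymethoxy)-2,4-bis(3-methylbut-2-enyl)pent-2-enedioate (racemic, E/Z mixture) | COC(=O)C(CC=C(C)C)=C(OCOC)C(CC=C(C)C)C(=O)OC
A3 | direct plan | 2-chloro-3',4'-dihydroxyacetophenone | O=C(CCl)c1ccc(O)c(O)c1
A4 | direct plan | 1-[3,4-bis(methoxymethoxy)phenyl]-2-(methoxymethoxy)butane-1,3-dione (racemic) | CC(=O)C(OCOC)C(=O)c1ccc(OCOC)c(OCOC)c1
A5 | direct plan | 1-[3,4-bis(methoxymethoxy)phenyl]-3-[2,6-dihydroxy-4-(methoxymethoxy)-3,5-bis(3-methylbut-2-enyl)phenyl]-2-(methoxymethoxy)propane-1,3-dione (racemic) | COCOC(C(=O)c1ccc(OCOC)c(OCOC)c1)C(=O)c1c(O)c(CC=C(C)C)c(OCOC)c(CC=C(C)C)c1O
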